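## Retrosynthetic overview

1. The C30 skeleton is read as two enantiomeric C12 cyclohexanones attached to the two α-carbons of adipic acid. Adipic acid supplies C-12, 11, 13, 13', 11' and 12', so the central CH2–CH2 bond is never made.
2. The butenolide of unit A (the last ring closed) comes from a γ-keto acid by loss of water. C-8 is set by equilibration.
3. Key disconnection C-7–C-11, α-carbon to α-carbon: an enolonium species of the (4R,5R)-ketone is joined to a silyl ketene acetal of the unit B lactone acid. C-11' is fixed in the same flask by convex-face protonation.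
4. The cis-lactone of unit B (the first heterocycle closed) comes from a keto diacid. That diacid is made by the same polarity-reversed union (C-7'–C-11') with the bis(ketene acetal) of adipic acid.
5. Both silyl enol ethers come from (+)- and (−)-verbenone by anti vinyl addition and cyclobutane fragmentation, so both carbocycles are carved out of the pinane ring.

Assumption: both verbenone enantiomers are bought (each is also one allylic oxidation from the matching cheap α-pinene); elemane locants are used, unprimed for the butenolide half (unit A) and primed for the saturated-lactone half (unit B).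

## Route

Step 1
Reactants: 1 (1R,5R)-(+)-verbenone; 2 vinylmagnesium bromide
Product: 3 (1R,4S,5S)-4-ethenyl-4,6,6-trimethylbicyclo[3.1.1]heptan-2-one
Conditions: CH2=CHMgBr (1.5 equiv), CuI (10 mol %), THF, −40 to 0 °C; aq NH4Cl
Reagents that add atoms: vinylmagnesium bromide, C=C[Mg]Br
Why: In this copper-catalysed conjugate addition the gem-dimethyl bridge blocks one face of the enone, so vinyl enters anti to it and sets the quaternary C-10' (methyl syn to the CMe2 bridge).

Step 2
Reactants: 3 vinyl adduct
Product: 4 (4S,5S)-5-ethenyl-5-methyl-4-(prop-1-en-2-yl)cyclohex-1-en-1-yl acetate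
Conditions: BF3·OEt2, Zn(OAc)2, Ac2O, rt
Reagents that add atoms: acetic anhydride, CC(=O)OC(C)=O
Why: In this Lewis-acid-induced cyclobutane fragmentation the strained bond between the α-bridgehead and CMe2 breaks and a methyl proton is lost to give the isopropenyl group, while the enol oxygen is acetylated regiospecifically at C-7'=C-8' and C-5' and C-10' are untouched (methyl cis to isopropenyl, the elemane pattern).

Step 3
Reactants: 4 enol acetate
Product: 6 [(4S,5S)-5-ethenyl-5-methyl-4-(prop-1-en-2-yl)cyclohex-1-en-1-yl]oxy-trimethylsilane, via lithium enolate 5 (not isolated)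
Conditions: MeLi (2.05 equiv), DME, 0 °C; Me3SiCl (2.5 equiv), −78 °C to rt; pentane, cold aq NaHCO3
Reagents that add atoms: chlorotrimethylsilane, C[Si](C)(C)Cl
Why: Enol acetate cleavage with methyllithium (House method) releases the regiodefined enolate without equilibration, and O-silylation keeps the C-7'=C-8' position with no stereocentre touched.

Step 4
Reactants: 7 adipic acid
Product: 9 1,1,6,6-tetrakis(trimethylsilyloxy)hexa-1,5-diene, via bis(trimethylsilyl) adipate 8 (not isolated)
Conditions: (Me3Si)2NH (1.1 equiv), 80 °C, evaporate; add to LiN(i-Pr)2 (2.3 equiv), THF, −78 °C; Me3SiCl (2.6 equiv), −78 °C to rt; pentane, filter, Kugelrohr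
Reagents that add atoms: hexamethyldisilazane, C[Si](C)(C)N[Si](C)(C)C; chlorotrimethylsilane, C[Si](C)(C)Cl
Why: Acid O-silylation followed by enolisation and O-silylation of the silyl ester (Ainsworth bis(silyl) ketene acetal synthesis) turns both α-carbons of adipic acid into neutral carbon nucleophiles with no double-bond geometry to control.

Step 5
Reactants: 6 silyl enol ether; 9 adipic acid bis(ketene acetal)
Product: 12 2-[(1R,4S,5S)-4-ethenyl-4-methyl-2-oxo-5-(prop-1-en-2-yl)cyclohexyl]hexanedioic acid (C-11' epimers), via enolonium species 10 (not isolated), via silylated adduct 11 (not isolated)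
Conditions: PhI(OAc)2 (1.05 equiv), BF3·OEt2 (1.6 equiv), CH2Cl2, −78 °C, add 6, 10 min; add 9 (3 equiv), −78 to −50 °C; 1 M NaOH, rt, 2 h; 1 M HCl
Reagents that add atoms: none
Why: Proposed new method: 6 exchanges onto BF3-activated PhI(OAc)2 to give the trivalent-iodine enolate 10, in which C-7' has become the electrophile, and the much more nucleophilic ketene acetal carbon of 9 (threefold excess to stop at mono-coupling) displaces PhI and joins two natively nucleophilic α-carbons; the closest known reaction type is the coupling of a preformed ketone enolonium species with a second trimethylsilyl enol ether to give unsymmetrical 1,4-diketones, the NaOH hold epimerises C-7' to the equatorial 7'R isomer, and C-11' is left mixed because it is reset in steps 7 and 11.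

Step 6
Reactants: 12 keto diacid
Product: 14 4-[(3aR,5S,6S,7aR)-6-ethenyl-6-methyl-2-oxo-5-(prop-1-en-2-yl)octahydro-1-benzofuran-3-yl]butanoic acid (C-11' epimers), via hydroxy diacid 13 (not isolated)
Conditions: LiBH(s-Bu)3 (3.5 equiv), THF, −78 to 0 °C; 1 M HCl, rt; extraction through aq NaHCO3
Reagents that add atoms: none
Why: In this substrate-controlled ketone reduction the axial C-10' methyl closes the axial trajectory, so the bulky borohydride attacks equatorially and gives the axial 8'R alcohol cis to the equatorial C-7' side chain, which closes the five-membered cis-lactone on acidification.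

Step 7
Reactants: 14 lactone acid
Product: 16 tris-silyl nucleophile (cyclic silyl ketene acetal of the lactone bearing a 4,4-bis(trimethylsilyloxy)but-3-enyl chain at C-11'), via trimethylsilyl ester 15 (not isolated)
Conditions: (Me3Si)2NH (0.6 equiv), THF, 60 °C, evaporate; add to LiN(i-Pr)2 (2.4 equiv), THF, −78 °C, 1 h; Me3SiCl (3 equiv), −78 °C to rt; pentane, filter, use crude
Reagents that add atoms: hexamethyldisilazane, C[Si](C)(C)N[Si](C)(C)C; chlorotrimethylsilane, C[Si](C)(C)Cl
Why: Inverse addition to excess amide enolises the lactone and the silyl ester together, so no acyl group is left for a Dieckmann closure, and O-silylation (Ainsworth type) flattens C-11', which makes both epimers of 14 converge.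

Step 8
Reactants: 17 (1S,5S)-(−)-verbenone; 2 vinylmagnesium bromide
Product: 18 (1S,4R,5R)-4-ethenyl-4,6,6-trimethylbicyclo[3.1.1]heptan-2-one
Conditions: CH2=CHMgBr (1.5 equiv), CuI (10 mol %), THF, −40 to 0 °C; aq NH4Cl
Reagents that add atoms: vinylmagnesium bromide, C=C[Mg]Br
Why: This is the mirror image of step 1 (copper-catalysed conjugate addition anti to the gem-dimethyl bridge), and it sets C-10 of unit A.

Step 9
Reactants: 18 ent-vinyl adduct
Product: 19 (4R,5R)-5-ethenyl-5-methyl-4-(prop-1-en-2-yl)cyclohex-1-en-1-yl acetate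
Conditions: BF3·OEt2, Zn(OAc)2, Ac2O, rt
Reagents that add atoms: acetic anhydride, CC(=O)OC(C)=O
Why: The same Lewis-acid-induced cyclobutane fragmentation as in step 2 retains C-5 and C-10 and places the enol acetate at C-7=C-8.

Step 10
Reactants: 19 ent-enol acetate
Product: 21 [(4R,5R)-5-ethenyl-5-methyl-4-(prop-1-en-2-yl)cyclohex-1-en-1-yl]oxy-trimethylsilane, via lithium enolate 20 (not isolated)
Conditions: MeLi (2.05 equiv), DME, 0 °C; Me3SiCl (2.5 equiv), −78 °C to rt; pentane, cold aq NaHCO3
Reagents that add atoms: chlorotrimethylsilane, C[Si](C)(C)Cl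
Why: Regiospecific enol acetate cleavage and O-silylation proceed as in step 3, with no stereocentre touched.

Step 11
Reactants: 21 ent-silyl enol ether; 16 tris-silyl nucleophile
Product: 24 2-[(4R,5R)-4-ethenyl-4-methyl-2-oxo-5-(prop-1-en-2-yl)cyclohexyl]-4-[(3S,3aR,5S,6S,7aR)-6-ethenyl-6-methyl-2-oxo-5-(prop-1-en-2-yl)octahydro-1-benzofuran-3-yl]butanoic acid (C-7 and C-11 unassigned), via enolonium species 22 (not isolated), via silylated adduct 23 (not isolated)
Conditions: PhI(OAc)2 (1.0 equiv), BF3·OEt2 (1.5 equiv), CH2Cl2, −78 °C, add 21, 10 min; add 16 (1.2 equiv), −78 to −50 °C; AcOH, −78 °C; H2O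
Reagents that add atoms: none
Why: Proposed new method: 21 exchanges onto BF3-activated PhI(OAc)2 to give 22, whose C-7 is now the electrophile, and of the two ketene acetals in 16 only the acyclic one has an unhindered CH terminus, so it displaces PhI and forges C-7–C-11 between two natively nucleophilic α-carbons, while the fully substituted cyclic ketene acetal survives in 23 until the cold acid quench protonates C-11' from the convex face that carries H-7' and H-8' and sets 11'S; C-7 and C-11 are erased in step 12, and the closest known reaction types are the enolonium cross-coupling of two different trimethylsilyl enol ethers and the kinetic protonation of cis-fused bicyclic lactone enolates.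

Step 12
Reactants: 24 γ-keto acid
Product: 26 target CNP0332736.1, via enol lactone 25 (not isolated)
Conditions: Ac2O (1.5 equiv), NaOAc (0.2 equiv), toluene, 80 °C; evaporate; DBU (0.2 equiv), CH2Cl2, rt
Reagents that add atoms: none
Why: In this classical keto acid to enol lactone dehydration followed by β,γ to α,β butenolide isomerisation, reversible deprotonation by DBU moves the double bond to C-7=C-11 and equilibrates C-8 to the more stable 8R epimer (C–O equatorial, trans to the axial C-10 methyl), while the far less acidic H-11' of the saturated lactone is not touched.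

## Compound list

1 | (1R,5R)-(+)-verbenone | CC1=CC(=O)[C@@H]2C[C@H]1C2(C)C | starting material
2 | vinylmagnesium bromide | C=C[Mg]Br | starting material
3 | (1R,4S,5S)-4-ethenyl-4,6,6-trimethylbicyclo[3.1.1]heptan-2-one | C=C[C@]1(C)CC(=O)[C@@H]2C[C@H]1C2(C)C | intermediate
4 | (4S,5S)-5-ethenyl-5-methyl-4-(prop-1-en-2-yl)cyclohex-1-en-1-yl acetate | CC(=O)OC1=CC[C@@H](C(C)=C)[C@](C)(C=C)C1 | intermediate
5 | lithium enolate of the (4S,5S)-ketone (C-7'=C-8') | [Li]OC1=CC[C@@H](C(C)=C)[C@](C)(C=C)C1 | intermediate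
6 | trimethylsilyl enol ether of the (4S,5S)-ketone | C[Si](C)(C)OC1=CC[C@@H](C(C)=C)[C@](C)(C=C)C1 | intermediate
7 | adipic acid | OC(=O)CCCCC(=O)O | starting material
8 | bis(trimethylsilyl) adipate | C[Si](C)(C)OC(=O)CCCCC(=O)O[Si](C)(C)C | intermediate
9 | 1,1,6,6-tetrakis(trimethylsilyloxy)hexa-1,5-diene | C[Si](C)(C)OC(O[Si](C)(C)C)=CCCC=C(O[Si](C)(C)C)O[Si](C)(C)C | intermediate
10 | enolonium species, acetoxy(phenyl)-λ3-iodanyl enolate of the (4S,5S)-ketone (drawn O-bound, BF3 omitted) | CC(=O)OI(c1ccccc1)OC1=CC[C@@H](C(C)=C)[C@](C)(C=C)C1 | intermediate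
11 | silylated adduct (silyl ester at C-12', distal bis(silyl) ketene acetal) | C[Si](C)(C)OC(O[Si](C)(C)C)=CCCC(C(=O)O[Si](C)(C)C)C1C[C@@H](C(C)=C)[C@](C)(C=C)CC1=O | intermediate
12 | 2-[(1R,4S,5S)-4-ethenyl-4-methyl-2-oxo-5-(prop-1-en-2-yl)cyclohexyl]hexanedioic acid | OC(=O)CCCC(C(O)=O)[C@H]1C[C@@H](C(C)=C)[C@](C)(C=C)CC1=O | intermediate
13 | 2-[(1R,2R,4S,5S)-4-ethenyl-2-hydroxy-4-methyl-5-(prop-1-en-2-yl)cyclohexyl]hexanedioic acid | OC(=O)CCCC(C(O)=O)[C@H]1C[C@@H](C(C)=C)[C@](C)(C=C)C[C@H]1O | intermediate
14 | 4-[(3aR,5S,6S,7aR)-6-ethenyl-6-methyl-2-oxo-5-(prop-1-en-2-yl)octahydro-1-benzofuran-3-yl]butanoic acid | OC(=O)CCCC1C(=O)O[C@@H]2C[C@@](C)(C=C)[C@H](C(=C)C)C[C@H]12 | intermediate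
15 | trimethylsilyl ester of 14 | C[Si](C)(C)OC(=O)CCCC1C(=O)O[C@@H]2C[C@@](C)(C=C)[C@H](C(=C)C)C[C@H]12 | intermediate
16 | tris-silyl nucleophile (cyclic plus acyclic silyl ketene acetal) | C[Si](C)(C)OC(O[Si](C)(C)C)=CCCC1=C(O[Si](C)(C)C)O[C@@H]2C[C@@](C)(C=C)[C@H](C(=C)C)C[C@H]12 | intermediate
17 | (1S,5S)-(−)-verbenone | CC1=CC(=O)[C@H]2C[C@@H]1C2(C)C | starting material
18 | (1S,4R,5R)-4-ethenyl-4,6,6-trimethylbicyclo[3.1.1]heptan-2-one | C=C[C@@]1(C)CC(=O)[C@H]2C[C@@H]1C2(C)C | intermediate
19 | (4R,5R)-5-ethenyl-5-methyl-4-(prop-1-en-2-yl)cyclohex-1-en-1-yl acetate | CC(=O)OC1=CC[C@H](C(C)=C)[C@@](C)(C=C)C1 | intermediate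
20 | lithium enolate of the (4R,5R)-ketone (C-7=C-8) | [Li]OC1=CC[C@H](C(C)=C)[C@@](C)(C=C)C1 | intermediate
21 | trimethylsilyl enol ether of the (4R,5R)-ketone | C[Si](C)(C)OC1=CC[C@H](C(C)=C)[C@@](C)(C=C)C1 | intermediate
22 | enolonium species of the (4R,5R)-ketone (drawn O-bound, BF3 omitted) | CC(=O)OI(c1ccccc1)OC1=CC[C@H](C(C)=C)[C@@](C)(C=C)C1 | intermediate
23 | silylated adduct (silyl ester at C-12, cyclic ketene acetal of unit B intact) | C=C[C@@]1(C)CC(=O)C(C[C@@H]1C(=C)C)C(C(=O)O[Si](C)(C)C)CCC3=C(O[Si](C)(C)C)O[C@@H]4C[C@@](C)(C=C)[C@H](C(=C)C)C[C@H]34 | intermediate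
24 | γ-keto acid (name as in step 11) | C=C[C@@]1(C)CC(=O)C(C[C@@H]1C(=C)C)C(C(=O)O)CC[C@@H]3C(=O)O[C@@H]4C[C@@](C)(C=C)[C@H](C(=C)C)C[C@H]34 | intermediate
25 | enol lactone (C-7=C-8, 2(3H)-furanone form of unit A) | C=C[C@@]1(C)CC2=C(C[C@@H]1C(=C)C)C(CC[C@@H]3C(=O)O[C@@H]4C[C@@](C)(C=C)[C@H](C(=C)C)C[C@H]34)C(=O)O2 | intermediate
26 | (5R,6R,7aR)-6-ethenyl-3-{2-[(3S,3aR,5S,6S,7aR)-6-ethenyl-6-methyl-2-oxo-5-(prop-1-en-2-yl)octahydro-1-benzofuran-3-yl]ethyl}-6-methyl-5-(prop-1-en-2-yl)-5,6,7,7a-tetrahydro-1-benzofuran-2(4H)-one | C=C[C@@]1(C)C[C@H]2OC(=O)C(CC[C@@H]3C(=O)O[C@@H]4C[C@@](C)(C=C)[C@H](C(=C)C)C[C@H]34)=C2C[C@@H]1C(=C)C | target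

## Step count and risks

Total step count: 12. Longest linear sequence: 8 steps (1, 2, 3, 5, 6, 7, 11, 12).

**Step 11 (most at risk).** A secondary cyclic enolonium species must pick the acyclic ketene acetal of a precious partner, and the spectator ketene acetal must wait for the quench. The fallback replaces the polar substitution with a radical chain.
- It sets out from 21. N-Iodosuccinimide in CH2Cl2 at −78 °C gives (4R,5R)-5-ethenyl-2-iodo-5-methyl-4-(prop-1-en-2-yl)cyclohexanone F1.
- Et3B and air with 2,6-lutidine at −20 °C then start an iodine-atom-transfer chain. The electrophilic α-keto radical from F1 adds to the CH terminus of 16.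
- The adduct collapses with loss of Me3SiI to 23, which is quenched as in step 11. The route is rejoined at 24.

**Step 5.** The same enolonium chemistry has to stop at mono-coupling of a bis-nucleophile in a BF3 medium.

**Step 6.** The free γ-keto diacid may sit as its lactol or as insoluble lithium salts and stall the hydride, and any equatorial alcohol would give the trans-lactone. The fallback masks both acids and lets the alkoxide close the ring on an ester.
- It sets out from 12. MeI and K2CO3 in DMF give dimethyl 2-[(1R,4S,5S)-4-ethenyl-4-methyl-2-oxo-5-(prop-1-en-2-yl)cyclohexyl]hexanedioate F2.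
- LiBH(s-Bu)3 (1.2 equiv, −78 °C to rt) gives methyl 4-[(3aR,5S,6S,7aR)-6-ethenyl-6-methyl-2-oxo-5-(prop-1-en-2-yl)octahydro-1-benzofuran-3-yl]butanoate F3.
- LiOH and then HCl return to 14.

Further compounds
F1 | step 11 | (4R,5R)-5-ethenyl-2-iodo-5-methyl-4-(prop-1-en-2-yl)cyclohexanone | C=C[C@@]1(C)CC(=O)C(I)C[C@@H]1C(=C)C
F2 | step 6 | dimethyl 2-[(1R,4S,5S)-4-ethenyl-4-methyl-2-oxo-5-(prop-1-en-2-yl)cyclohexyl]hexanedioate | COC(=O)CCCC(C(=O)OC)[C@H]1C[C@@H](C(C)=C)[C@](C)(C=C)CC1=O
F3 | step 6 | methyl 4-[(3aR,5S,6S,7aR)-6-ethenyl-6-methyl-2-oxo-5-(prop-1-en-2-yl)octahydro-1-benzofuran-3-yl]butanoate | COC(=O)CCCC1C(=O)O[C@@H]2C[C@@](C)(C=C)[C@H](C(=C)C)C[C@H]12
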